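**Retrosynthetic overview**

- The feature that carries the route is the central benzene ring, numbered C1 (OMe), C2, C3 (OH), C4, C5 (2‑arylethyl), C6, with 4‑hydroxybenzyl on C2, C4 and C6: it has no ring hydrogen and two meta oxygens at C1/C3, the pattern a vinylketene–ynol ether benzannulation produces.
- Key disconnection: C1–C2 and C3–C4, with the ring closed through C1–C6. This gives a 2,4‑dibenzyl‑3‑arylethylcyclobutenone (supplies C1, C6, C5, C4) and a benzyl‑substituted siloxyalkyne (supplies C2, C3).
- The cyclobutenone comes from a 3‑siloxycyclobutenone (monoalkylketene plus the same siloxyalkyne, [2+2]) by arylethyl‑metal 1,2‑addition and acid‑induced carbonyl transposition. The siloxyalkyne comes from an arylacetate by the Kowalski ynolate rearrangement.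
- Ring order: the sacrificial four‑membered ring first, then the central benzene ring, which is the only ring of the target that is built (the four outer arenes are bought). End game: O‑methylation, desilylation, hydrogenolysis of four benzyl ethers.

Key step: step 5

Assumption: the target has no stereogenic element, so its constitution alone defines the single compound asked for; the ester, the acid and the bromide used as starting materials are taken as catalogue compounds.

**Route**

Step 1
Reactants: 1 ethyl [4-(benzyloxy)phenyl]acetate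
Product: 4 {3-[4-(benzyloxy)phenyl]prop-1-yn-1-yl}oxy(triisopropyl)silane, via lithium dibromoenolate 2 (not isolated), via lithium ynolate 3 (not isolated)
Conditions: CH2Br2, LiTMP (2.1 equiv), THF, −78 °C; n-BuLi, −78 → 0 °C; TIPSCl, 0 °C → rt
Reagents that add atoms: dibromomethane BrCBr; chlorotriisopropylsilane CC(C)[Si](Cl)(C(C)C)C(C)C
Why: In the Kowalski ester-to-ynolate rearrangement LiCHBr2 should add to the ester carbonyl at −78 °C faster than it enolises it, the derived dibromoketone enolate 2 should undergo Br–Li exchange and 1,2-shift to ynolate 3, and the bulky silyl chloride should capture 3 on oxygen to give the siloxyalkyne.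

Step 2
Reactants: 5 3-[4-(benzyloxy)phenyl]propanoic acid
Product: 6 3-[4-(benzyloxy)phenyl]propanoyl chloride
Conditions: (COCl)2, DMF (cat.), CH2Cl2, 0 °C → rt; concentrate, use crude
Reagents that add atoms: oxalyl chloride O=C(Cl)C(=O)Cl
Why: Vilsmeier-catalysed acid chloride formation is standard and leaves the aryl benzyl ether untouched.

Step 3
Reactants: 6 3-[4-(benzyloxy)phenyl]propanoyl chloride; 4 {3-[4-(benzyloxy)phenyl]prop-1-yn-1-yl}oxy(triisopropyl)silane
Product: 8 2,4-bis[4-(benzyloxy)benzyl]-3-[(triisopropylsilyl)oxy]cyclobut-2-en-1-one (racemic), via monoalkylketene 7 (not isolated)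
Conditions: Et3N, CH2Cl2, 0 °C → rt, slow addition of 6 to 4 and the amine
Reagents that add atoms: none
Why: Dehydrochlorination should release ketene 7 at low stationary concentration, and its [2+2] cycloaddition with the electron-rich siloxyalkyne (ketene–ynol ether cycloaddition, nucleophilic benzyl-bearing alkyne carbon onto the ketene carbonyl carbon) should give the 3-siloxycyclobutenone, whose one stereocentre forms racemic and is erased later.

Step 4
Reactants: 8 2,4-bis[4-(benzyloxy)benzyl]-3-[(triisopropylsilyl)oxy]cyclobut-2-en-1-one; 9 1-(benzyloxy)-3-(2-bromoethyl)benzene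
Product: 12 2,4-bis[4-(benzyloxy)benzyl]-3-{2-[3-(benzyloxy)phenyl]ethyl}cyclobut-2-en-1-one (racemic), via Grignard reagent 10 (not isolated), via tertiary cyclobutenol 11 (not isolated)
Conditions: Mg, THF, rt (9 → 10); anhydrous CeCl3, THF, −78 °C; 8, −78 → 0 °C; 1 M HCl, THF, rt
Reagents that add atoms: none
Why: Cerium-mediated 1,2-addition (Imamoto conditions) to the hindered vinylogous silyl ester, then acid-induced ionisation and desilylation of carbinol 11 (Stork–Danheiser-type carbonyl transposition), should move the carbonyl to the former siloxy carbon and place the arylethyl group at C3; the carbinol diastereomers converge and the remaining centre is racemic and irrelevant.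

Step 5
Reactants: 12 2,4-bis[4-(benzyloxy)benzyl]-3-{2-[3-(benzyloxy)phenyl]ethyl}cyclobut-2-en-1-one; 4 {3-[4-(benzyloxy)phenyl]prop-1-yn-1-yl}oxy(triisopropyl)silane
Product: 17 2,4,6-tris[4-(benzyloxy)benzyl]-5-{2-[3-(benzyloxy)phenyl]ethyl}-3-(triisopropylsilyloxy)phenol, via vinylketene 13 (not isolated), via 4-alkenylcyclobutenone 14 (not isolated), via dienylketene 15 (not isolated), via cyclohexa-2,4-dienone 16 (not isolated)
Conditions: 4 (1.5 equiv), toluene, 80 °C then 110 °C, sealed tube, argon
Reagents that add atoms: none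
Why: Conrotatory 4π opening of 12 at its C(=O)–CH bond (the 4-benzyl group turning outward) should give vinylketene 13, whose ketene C=C adds [2+2] to siloxyalkyne 4 to give 14; 14 opens again (4π) to dienylketene 15, which closes to dienone 16 and tautomerises to phenol 17. The closest known reaction is the Danheiser benzannulation of cyclobutenones with alkoxy- or siloxyalkynes, of which this is a direct case. The benzene ring is closed by disrotatory 6π electrocyclisation of 15, which joins the ketene carbon (ring C1) to C6 after the cycloaddition has formed C1–C2 and C3–C4. No stereocentre is created, and the racemic centres of 12, 14 and 16 disappear on aromatisation. The step needs one regiochemistry in the ketene–alkyne cycloaddition, and the polarisation of the ynol ether secures it: its nucleophilic benzyl-bearing carbon attacks the electrophilic ketene carbonyl carbon, which puts the siloxy carbon meta to the new hydroxyl. Because each partner carries its substituents into the ring, the hexasubstituted pattern is assembled without any substitution on an arene, and the OH/OSi pair is formed already differentiated.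

Step 6
Reactants: 17 2,4,6-tris[4-(benzyloxy)benzyl]-5-{2-[3-(benzyloxy)phenyl]ethyl}-3-(triisopropylsilyloxy)phenol
Product: 18 {2,4,6-tris[4-(benzyloxy)benzyl]-3-{2-[3-(benzyloxy)phenyl]ethyl}-5-methoxyphenoxy}triisopropylsilane
Conditions: NaH, MeI, THF–DMF (4:1), 0 °C → rt
Reagents that add atoms: iodomethane CI
Why: Williamson etherification of the only free hydroxyl should proceed even between two ortho benzyl groups with the small electrophile, while the TIPS and benzyl ethers are inert to NaH/MeI.

Step 7
Reactants: 18 {2,4,6-tris[4-(benzyloxy)benzyl]-3-{2-[3-(benzyloxy)phenyl]ethyl}-5-methoxyphenoxy}triisopropylsilane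
Product: 19 2,4,6-tris[4-(benzyloxy)benzyl]-3-{2-[3-(benzyloxy)phenyl]ethyl}-5-methoxyphenol
Conditions: TBAF, AcOH, THF, 0 °C → rt
Reagents that add atoms: none
Why: Fluoride-induced Si–O cleavage of the aryl silyl ether (buffered TBAF desilylation) should free the C3 phenol without touching the methyl or benzyl ethers, the acetic acid keeping the electron-rich phenoxide protonated.

Step 8
Reactants: 19 2,4,6-tris[4-(benzyloxy)benzyl]-3-{2-[3-(benzyloxy)phenyl]ethyl}-5-methoxyphenol
Product: 20 2,4,6-tris(4-hydroxybenzyl)-3-[2-(3-hydroxyphenyl)ethyl]-5-methoxyphenol (CNP0262401.0)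
Conditions: H2 (1 atm), 10% Pd/C, EtOAc–MeOH, rt
Reagents that add atoms: none
Why: Catalytic hydrogenolysis should cleave the four aryl benzyl ethers, while the aryl methyl ether and the diarylmethane C–C bonds are stable at 1 atm over Pd/C.

**Compound list**

1 | ethyl [4-(benzyloxy)phenyl]acetate | CCOC(=O)Cc1ccc(OCc2ccccc2)cc1 | starting material
2 | lithium 3-[4-(benzyloxy)phenyl]-1,1-dibromoprop-1-en-2-olate | [Li+].[O-]C(Cc1ccc(OCc2ccccc2)cc1)=C(Br)Br | intermediate
3 | lithium 3-[4-(benzyloxy)phenyl]prop-1-yn-1-olate | [Li+].[O-]C#CCc1ccc(OCc2ccccc2)cc1 | intermediate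
4 | {3-[4-(benzyloxy)phenyl]prop-1-yn-1-yl}oxy(triisopropyl)silane | CC(C)[Si](OC#CCc1ccc(OCc2ccccc2)cc1)(C(C)C)C(C)C | intermediate
5 | 3-[4-(benzyloxy)phenyl]propanoic acid | O=C(O)CCc1ccc(OCc2ccccc2)cc1 | starting material
6 | 3-[4-(benzyloxy)phenyl]propanoyl chloride | O=C(Cl)CCc1ccc(OCc2ccccc2)cc1 | intermediate
7 | 3-[4-(benzyloxy)phenyl]prop-1-en-1-one (monoalkylketene) | O=C=CCc1ccc(OCc2ccccc2)cc1 | intermediate
8 | 2,4-bis[4-(benzyloxy)benzyl]-3-[(triisopropylsilyl)oxy]cyclobut-2-en-1-one (racemic) | O=C1C(Cc2ccc(OCc3ccccc3)cc2)C(O[Si](C(C)C)(C(C)C)C(C)C)=C1Cc1ccc(OCc2ccccc2)cc1 | intermediate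
9 | 1-(benzyloxy)-3-(2-bromoethyl)benzene | BrCCc1cccc(OCc2ccccc2)c1 | starting material
10 | {2-[3-(benzyloxy)phenyl]ethyl}magnesium bromide | Br[Mg]CCc1cccc(OCc2ccccc2)c1 | intermediate
11 | 2,4-bis[4-(benzyloxy)benzyl]-1-{2-[3-(benzyloxy)phenyl]ethyl}-3-[(triisopropylsilyl)oxy]cyclobut-2-en-1-ol (diastereomer mixture, racemic) | OC1(CCc2cccc(OCc3ccccc3)c2)C(Cc2ccc(OCc3ccccc3)cc2)=C(O[Si](C(C)C)(C(C)C)C(C)C)C1Cc1ccc(OCc2ccccc2)cc1 | intermediate
12 | 2,4-bis[4-(benzyloxy)benzyl]-3-{2-[3-(benzyloxy)phenyl]ethyl}cyclobut-2-en-1-one (racemic) | O=C1C(Cc2ccc(OCc3ccccc3)cc2)C(CCc2cccc(OCc3ccccc3)c2)=C1Cc1ccc(OCc2ccccc2)cc1 | intermediate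
13 | 2-[4-(benzyloxy)benzyl]-5-[4-(benzyloxy)phenyl]-3-{2-[3-(benzyloxy)phenyl]ethyl}penta-1,3-dien-1-one (vinylketene) | O=C=C(Cc1ccc(OCc2ccccc2)cc1)C(CCc1cccc(OCc2ccccc2)c1)=CCc1ccc(OCc2ccccc2)cc1 | intermediate
14 | 2,4-bis[4-(benzyloxy)benzyl]-4-{1-[3-(benzyloxy)phenyl]-5-[4-(benzyloxy)phenyl]pent-3-en-3-yl}-3-[(triisopropylsilyl)oxy]cyclobut-2-en-1-one (racemic) | O=C1C(Cc2ccc(OCc3ccccc3)cc2)=C(O[Si](C(C)C)(C(C)C)C(C)C)C1(Cc1ccc(OCc2ccccc2)cc1)C(CCc1cccc(OCc2ccccc2)c1)=CCc1ccc(OCc2ccccc2)cc1 | intermediate
15 | 2,4-bis[4-(benzyloxy)benzyl]-7-[4-(benzyloxy)phenyl]-5-{2-[3-(benzyloxy)phenyl]ethyl}-3-[(triisopropylsilyl)oxy]hepta-1,3,5-trien-1-one (dienylketene) | O=C=C(Cc1ccc(OCc2ccccc2)cc1)C(O[Si](C(C)C)(C(C)C)C(C)C)=C(Cc1ccc(OCc2ccccc2)cc1)C(CCc1cccc(OCc2ccccc2)c1)=CCc1ccc(OCc2ccccc2)cc1 | intermediate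
16 | 2,4,6-tris[4-(benzyloxy)benzyl]-5-{2-[3-(benzyloxy)phenyl]ethyl}-3-[(triisopropylsilyl)oxy]cyclohexa-2,4-dien-1-one (racemic) | O=C1C(Cc2ccc(OCc3ccccc3)cc2)=C(O[Si](C(C)C)(C(C)C)C(C)C)C(Cc2ccc(OCc3ccccc3)cc2)=C(CCc2cccc(OCc3ccccc3)c2)C1Cc1ccc(OCc2ccccc2)cc1 | intermediate
17 | 2,4,6-tris[4-(benzyloxy)benzyl]-5-{2-[3-(benzyloxy)phenyl]ethyl}-3-(triisopropylsilyloxy)phenol | Oc1c(Cc2ccc(OCc3ccccc3)cc2)c(O[Si](C(C)C)(C(C)C)C(C)C)c(Cc2ccc(OCc3ccccc3)cc2)c(CCc2cccc(OCc3ccccc3)c2)c1Cc1ccc(OCc2ccccc2)cc1 | intermediate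
18 | {2,4,6-tris[4-(benzyloxy)benzyl]-3-{2-[3-(benzyloxy)phenyl]ethyl}-5-methoxyphenoxy}triisopropylsilane | COc1c(Cc2ccc(OCc3ccccc3)cc2)c(O[Si](C(C)C)(C(C)C)C(C)C)c(Cc2ccc(OCc3ccccc3)cc2)c(CCc2cccc(OCc3ccccc3)c2)c1Cc1ccc(OCc2ccccc2)cc1 | intermediate
19 | 2,4,6-tris[4-(benzyloxy)benzyl]-3-{2-[3-(benzyloxy)phenyl]ethyl}-5-methoxyphenol | COc1c(Cc2ccc(OCc3ccccc3)cc2)c(O)c(Cc2ccc(OCc3ccccc3)cc2)c(CCc2cccc(OCc3ccccc3)c2)c1Cc1ccc(OCc2ccccc2)cc1 | intermediate
20 | 2,4,6-tris(4-hydroxybenzyl)-3-[2-(3-hydroxyphenyl)ethyl]-5-methoxyphenol | COc1c(Cc2ccc(O)cc2)c(O)c(Cc2ccc(O)cc2)c(CCc2cccc(O)c2)c1Cc1ccc(O)cc1 | target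

**Step count**

Total steps: 8. Longest linear sequence: 7 (steps 1, 3, 4, 5, 6, 7, 8 from ester 1; equally steps 2–8 from acid 5).

**Steps most likely to fail, with fallbacks**

Step 5. The risk is that siloxyalkyne 4 is consumed thermally (1,3-silyl shift to a silylketene and oligomerisation) faster than the crowded cyclobutenone 12 opens, or that the dienylketene is acylated or otherwise intercepted before it electrocyclises. The fallback changes the alkyne partner and shortens the end game. Because the benzyl groups on C2, C4 and C6 are identical, exchanging OH and OMe between C1 and C3 gives the same compound, so the methyl ether can be carried in on the alkyne. Lithium methoxyacetylide (from chloroacetaldehyde dimethyl acetal and LiNEt2 in THF) would be alkylated with commercial 4-(benzyloxy)benzyl bromide in THF–DMPU to give 1-(benzyloxy)-4-(3-methoxyprop-2-yn-1-yl)benzene F1, a methyl ynol ether with no silyl group to migrate and no β-hydrogen for retro-ene loss. The fallback sets out from 12: heating 12 with F1 in toluene (the alkoxyalkyne form of the same benzannulation) should give 19 directly, with the free hydroxyl on the ketone-derived carbon and the methoxy group on the alkyne-derived carbon. The route is rejoined at 19, and steps 6 and 7 fall away.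

Step 3. The risk is that the monoalkylketene dimerises under amine and ammonium-salt catalysis faster than it is captured by 4, and that 4 is acylated directly by the acid chloride. The fallback generates the same ketene without base, by a photochemical Wolff rearrangement. It sets out from 1: saponification (LiOH, THF–H2O) should give [4-(benzyloxy)phenyl]acetic acid F2; oxalyl chloride with catalytic DMF should give [4-(benzyloxy)phenyl]acetyl chloride F3; excess diazomethane in Et2O at 0 °C should give 1-[4-(benzyloxy)phenyl]-3-diazopropan-2-one F4. Irradiation of F4 (Pyrex-filtered medium-pressure Hg lamp, CH2Cl2, rt) in the presence of 4 should release ketene 7 by 1,2-shift of the arylmethyl group at low concentration in a neutral medium. Its [2+2] cycloaddition with 4 then rejoins the route at 8.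

Step 1. The risk is deprotonation at the benzylic, ester-activated α-position of 1 by LiCHBr2 or LiTMP in competition with carbonyl addition, and base attack on the benzyl ether during the warm-up with alkyllithium. The fallback reaches the same ynolate by reductive lithiation of an α,α-dibromo ester (Shindo ynolate synthesis), in which no nucleophile has to add to an enolisable ester. It sets out from 5: Fischer esterification (EtOH, cat. H2SO4) should give ethyl 3-[4-(benzyloxy)phenyl]propanoate F5. Two successive enolate brominations (LDA, BrCCl2CCl2Br, THF, −78 °C) should give ethyl 2,2-dibromo-3-[4-(benzyloxy)phenyl]propanoate F6. Treatment of F6 with t-BuLi (4 equiv, THF, −78 → 0 °C) should effect double Br–Li exchange and loss of ethoxide to give lithium ynolate 3. Silylation with TIPSCl as in step 1 rejoins the route at 4.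

**Further compounds**

F1 | step 5 | 1-(benzyloxy)-4-(3-methoxyprop-2-yn-1-yl)benzene | COC#CCc1ccc(OCc2ccccc2)cc1
F2 | step 3 | [4-(benzyloxy)phenyl]acetic acid | O=C(O)Cc1ccc(OCc2ccccc2)cc1
F3 | step 3 | [4-(benzyloxy)phenyl]acetyl chloride | O=C(Cl)Cc1ccc(OCc2ccccc2)cc1
F4 | step 3 | 1-[4-(benzyloxy)phenyl]-3-diazopropan-2-one | [N-]=[N+]=CC(=O)Cc1ccc(OCc2ccccc2)cc1
F5 | step 1 | ethyl 3-[4-(benzyloxy)phenyl]propanoate | CCOC(=O)CCc1ccc(OCc2ccccc2)cc1
F6 | step 1 | ethyl 2,2-dibromo-3-[4-(benzyloxy)phenyl]propanoate | CCOC(=O)C(Br)(Br)Cc1ccc(OCc2ccccc2)cc1
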